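**Plan**
- Retrosynthesis: the acetate and the bond between the carbinol carbon and butenolide C-4 are cut first. Then the two ring bonds of the α-alkylidene-γ-butyrolactone (ring O1–C2(=O)–C3–C4–C5) are cut together: C4H2–C5H(O) and C2(=O)–C3. This leaves a (Z)-2-bromoallyl bromide on the chain and prenyl N,N-diisopropylcarbamate.
- Enabling feature: ring C5 is both O-bound and allylic, so as its carbamate it can be lithiated (α-oxy allyl anion, polarity reversal of a carbinol carbon), and the carbamate C=O is the future lactone C2. Ring C3 is an alkene carbon next to the ring CH2, so a 2-bromoallyl bromide supplies an electrophilic CH2 and a latent vinyl anion.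
- Forward order: farnesyl bromide is homologated, its terminal alkene degraded to an aldehyde, and this is converted to the (Z)-bromoallyl bromide. The lactone C–C frame is made in step 9 and the ring closed in step 10. The preformed butenolide ring is attached last.
- Stereochemistry: lactone C5 (S) comes from sparteine-controlled lithiation and invertive alkylation. The Z-alkylidene comes from the (Z)-bromoalkene and stereoretentive Br/Li exchange. The E,E-olefins come from farnesyl bromide. The acetoxy carbinol (R) comes from a CBS reduction.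

Key step: step 9

Assumption: the sense of induction in step 9 follows the precedent for lithiated 2-alkenyl carbamates (pro-S deprotonation by (−)-sparteine, invertive alkylation), so (+)-sparteine is specified; if the sense proves opposite, the antipodal diamine is used.

**Route**

Step 1
Reactants: 1 (2E,6E)-farnesyl bromide
Product: 3 (3E,7E)-homofarnesol, via silane 2 (not isolated)
Conditions: ClMgCH2SiMe2(OiPr), Li2CuCl4 (cat.), THF, 0 °C; then 30% H2O2, KF, KHCO3, THF/MeOH, rt
Reagents that add atoms: [(isopropoxydimethylsilyl)methyl]magnesium chloride, CC(C)O[Si](C)(C)C[Mg]Cl; hydrogen peroxide, OO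
Why: Copper-catalysed SN2 coupling of the primary allylic bromide with the silylmethyl Grignard reagent followed by Tamao–Fleming oxidation is a standard nucleophilic hydroxymethylation that leaves the E,E-olefins untouched.

Step 2
Reactants: 3 (3E,7E)-homofarnesol
Product: 4 homofarnesyl TBDPS ether
Conditions: TBDPSCl, imidazole, DMF, rt
Reagents that add atoms: tert-butyl(chloro)diphenylsilane, CC(C)(C)[Si](Cl)(c1ccccc1)c1ccccc1
Why: Standard silylation of a primary alcohol; TBDPS is chosen to survive periodic acid and the organolithium reagents of step 9.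

Step 3
Reactants: 4 homofarnesyl TBDPS ether
Product: 6 terminal epoxide, via bromohydrin 5 (not isolated)
Conditions: NBS, THF/H2O, 0 °C; then K2CO3, MeOH, rt
Reagents that add atoms: water, O
Why: Bromohydrin formation with NBS in aqueous THF is selective for the terminal trisubstituted alkene of polyprenyl chains, and base closes the epoxide; its stereocenter is removed in step 4.

Step 4
Reactants: 6 terminal epoxide
Product: 7 (4E,8E)-11-[(tert-butyldiphenylsilyl)oxy]-4,8-dimethylundeca-4,8-dienal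
Conditions: H5IO6, THF/Et2O, 0 °C
Reagents that add atoms: none
Why: Periodic acid opens the epoxide and cleaves the resulting glycol to the aldehyde and acetone (oxidative glycol cleavage).

Step 5
Reactants: 7 the dienal
Product: 8 ethyl (2Z,6E,10E)-2-bromo-13-[(tert-butyldiphenylsilyl)oxy]-6,10-dimethyltrideca-2,6,10-trienoate
Conditions: Ph3P=C(Br)CO2Et, CH2Cl2, rt
Reagents that add atoms: ethyl 2-bromo-2-(triphenyl-λ5-phosphanylidene)acetate, CCOC(=O)C(Br)=P(c1ccccc1)(c1ccccc1)c1ccccc1
Why: Wittig olefination with the stabilised α-bromo ylide should give mainly the (Z)-2-bromo enoate, with the ester trans and the bromine cis to the chain.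

Step 6
Reactants: 8 the bromo enoate
Product: 9 (2Z,6E,10E)-2-bromo-13-[(tert-butyldiphenylsilyl)oxy]-6,10-dimethyltrideca-2,6,10-trien-1-ol
Conditions: DIBAL-H, CH2Cl2, −78 °C
Reagents that add atoms: none
Why: 1,2-Reduction of the enoate to the allylic alcohol leaves the vinylic bromide and the alkene geometry unchanged.

Step 7
Reactants: 9 the bromoallylic alcohol
Product: 10 {[(3E,7E,11Z)-12,13-dibromo-4,8-dimethyltrideca-3,7,11-trien-1-yl]oxy}(tert-butyl)diphenylsilane
Conditions: CBr4, PPh3, CH2Cl2, 0 °C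
Reagents that add atoms: carbon tetrabromide, BrC(Br)(Br)Br
Why: Appel bromination converts the primary allylic alcohol into the primary allylic bromide without allylic transposition.

Step 8
Reactants: 11 3-methylbut-2-en-1-ol
Product: 12 3-methylbut-2-en-1-yl N,N-diisopropylcarbamate
Conditions: NaH, THF, 0 °C; ClC(O)N(iPr)2, rt
Reagents that add atoms: N,N-diisopropylcarbamoyl chloride, CC(C)N(C(C)C)C(Cl)=O
Why: Standard O-carbamoylation of the alkoxide; the carbamate carbonyl carbon is the future lactone carbonyl.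

Step 9
Reactants: 12 3-methylbut-2-en-1-yl N,N-diisopropylcarbamate; 10 the (Z)-bromoallyl bromide
Product: 16 (2Z,6E,10E)-13-[(tert-butyldiphenylsilyl)oxy]-2-[(2S)-2-hydroxy-4-methylpent-3-en-1-yl]-6,10-dimethyl-N,N-diisopropyltrideca-2,6,10-trienamide, via lithiated carbamate 13 (not isolated), via alkylated carbamate 14 (not isolated), via alkenyllithium 15 (not isolated)
Conditions: 12 (1.5 equiv), n-BuLi, (+)-sparteine, PhMe, −78 °C; 10 (1.0 equiv), −78 °C; then THF, t-BuLi (2.2 equiv), −78 → −20 °C; aq NH4Cl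
Reagents that add atoms: none
Why: n-BuLi/(+)-sparteine removes one enantiotopic proton of 12 at the carbon that is both O-bound and allylic, and the α-oxy allyllithium 13 displaces the primary bromide of 10 by SN2 to give 14; t-BuLi then exchanges the vinylic bromine with retention (15) and the alkenyllithium adds to the carbamate C=O, whose collapse moves the carbamoyl group from O to C. The closest known reaction types are the sparteine-mediated α-lithiation–alkylation of O-(2-alkenyl) carbamates and the anionic homo-Fries (1,4 O→C carbamoyl) shift of ortho-lithiated benzyl carbamates, here run in one flask as a formal [3+2] union. Ring closure is a 5-exo-trig addition to the carbamate carbonyl giving a five-membered tetrahedral intermediate that opens by C–O cleavage, so the isolated product is the open hydroxy amide and the O–C(=O) bond is restored in step 10. The new carbinol stereocenter (S) is controlled by the chiral diamine through the configuration of 13 and invertive substitution at the lithium-bearing carbon. The step needs α- over γ-alkylation (secured by the fully substituted CMe2 terminus), SN2 over SN2′ on 10 (primary CH2Br), Br/Li exchange faster than attack on the hindered diisopropylcarbamate, and retention of the Z-alkene (alkenyllithiums are configurationally stable at −78 °C).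

Step 10
Reactants: 16 the hydroxy amide
Product: 17 (3Z,5S)-3-[(4E,8E)-11-[(tert-butyldiphenylsilyl)oxy]-4,8-dimethylundeca-4,8-dien-1-ylidene]-5-(2-methylprop-1-en-1-yl)oxolan-2-one
Conditions: MeOTf, 2,6-di-tert-butyl-4-methylpyridine, CH2Cl2, 0 °C → rt; aq NaHCO3
Reagents that add atoms: none
Why: O-Methylation of the amide gives an imidate salt that the neighbouring hydroxyl attacks (5-exo-trig); loss of the amine and demethylation of the alkoxycarbenium ion should give the lactone without ionising the allylic C–O stereocenter.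

Step 11
Reactants: 17 the silyl lactone
Product: 18 (3Z,5S)-3-[(4E,8E)-11-hydroxy-4,8-dimethylundeca-4,8-dien-1-ylidene]-5-(2-methylprop-1-en-1-yl)oxolan-2-one
Conditions: HF·pyridine, pyridine, THF, 0 °C → rt
Reagents that add atoms: none
Why: Buffered fluoride desilylation frees the primary alcohol and should spare the alkylidene lactone.

Step 12
Reactants: 18 the hydroxy lactone
Product: 19 (3E,7E)-4,8-dimethyl-11-[(3Z,5S)-5-(2-methylprop-1-en-1-yl)-2-oxooxolan-3-ylidene]undeca-3,7-dienal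
Conditions: Dess–Martin periodinane, NaHCO3, CH2Cl2, 0 °C; used at once
Reagents that add atoms: none
Why: Buffered Dess–Martin oxidation gives the β,γ-unsaturated aldehyde without moving the olefin into conjugation.

Step 13
Reactants: 19 the aldehyde; 20 4-bromofuran-2(5H)-one
Product: 21 (3Z,5S)-3-[(4E,8E)-11-hydroxy-4,8-dimethyl-11-(5-oxo-2,5-dihydrofuran-3-yl)undeca-4,8-dien-1-ylidene]-5-(2-methylprop-1-en-1-yl)oxolan-2-one (both C-11 epimers)
Conditions: CrCl2, NiCl2 (cat.), DMF, rt
Reagents that add atoms: none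
Why: Nozaki–Hiyama–Kishi coupling: nickel inserts into the vinylic C–Br bond, the alkenylchromium adds chemoselectively to the aldehyde, and the uncontrolled carbinol center is erased in step 14.

Step 14
Reactants: 21 the carbinol mixture
Product: 22 (3Z,5S)-3-[(4E,8E)-4,8-dimethyl-11-oxo-11-(5-oxo-2,5-dihydrofuran-3-yl)undeca-4,8-dien-1-ylidene]-5-(2-methylprop-1-en-1-yl)oxolan-2-one
Conditions: Dess–Martin periodinane, NaHCO3, CH2Cl2, 0 °C
Reagents that add atoms: none
Why: Neutral oxidation of the secondary alcohol gives the 4-acylbutenolide without enolising the doubly activated CH2.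

Step 15
Reactants: 22 the ketone
Product: 23 (3Z,5S)-3-[(4E,8E,11R)-11-hydroxy-4,8-dimethyl-11-(5-oxo-2,5-dihydrofuran-3-yl)undeca-4,8-dien-1-ylidene]-5-(2-methylprop-1-en-1-yl)oxolan-2-one
Conditions: (S)-Me-CBS (20 mol%), catecholborane, PhMe/CH2Cl2, −78 °C
Reagents that add atoms: none
Why: Corey–Bakshi–Shibata reduction with the sp2 butenolide as the large group and the CH2 as the small group should give the (R)-carbinol with the (S)-oxazaborolidine, by analogy with aryl and alkenyl ketones.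

Step 16
Reactants: 23 the (R)-carbinol
Product: 24 (1R,3E,7E)-4,8-dimethyl-11-[(3Z,5S)-5-(2-methylprop-1-en-1-yl)-2-oxooxolan-3-ylidene]-1-(5-oxo-2,5-dihydrofuran-3-yl)undeca-3,7-dien-1-yl acetate
Conditions: Ac2O, pyridine, DMAP (cat.), CH2Cl2, 0 °C
Reagents that add atoms: acetic anhydride, CC(=O)OC(C)=O
Why: Standard acetylation of the secondary alcohol with retention at the carbinol center.

**Compound list**

1 | (2E,6E)-farnesyl bromide | BrC/C=C(\C)CC/C=C(\C)CCC=C(C)C | starting material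
2 | isopropoxy(dimethyl)[(3E,7E)-4,8,12-trimethyltrideca-3,7,11-trien-1-yl]silane (not isolated) | CC(C)O[Si](C)(C)CC/C=C(\C)CC/C=C(\C)CCC=C(C)C | intermediate
3 | (3E,7E)-4,8,12-trimethyltrideca-3,7,11-trien-1-ol (homofarnesol) | OCC/C=C(\C)CC/C=C(\C)CCC=C(C)C | intermediate
4 | tert-butyl(diphenyl){[(3E,7E)-4,8,12-trimethyltrideca-3,7,11-trien-1-yl]oxy}silane | CC(C)(C)[Si](c1ccccc1)(c1ccccc1)OCC/C=C(\C)CC/C=C(\C)CCC=C(C)C | intermediate
5 | (6E,10E)-3-bromo-13-[(tert-butyldiphenylsilyl)oxy]-2,6,10-trimethyltrideca-6,10-dien-2-ol (not isolated) | CC(C)(C)[Si](c1ccccc1)(c1ccccc1)OCC/C=C(\C)CC/C=C(\C)CCC(Br)C(C)(C)O | intermediate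
6 | tert-butyl{[(3E,7E)-10-(3,3-dimethyloxiran-2-yl)-4,8-dimethyldeca-3,7-dien-1-yl]oxy}diphenylsilane | CC(C)(C)[Si](c1ccccc1)(c1ccccc1)OCC/C=C(\C)CC/C=C(\C)CCC1OC1(C)C | intermediate
7 | (4E,8E)-11-[(tert-butyldiphenylsilyl)oxy]-4,8-dimethylundeca-4,8-dienal | CC(C)(C)[Si](c1ccccc1)(c1ccccc1)OCC/C=C(\C)CC/C=C(\C)CCC=O | intermediate
8 | ethyl (2Z,6E,10E)-2-bromo-13-[(tert-butyldiphenylsilyl)oxy]-6,10-dimethyltrideca-2,6,10-trienoate | CC(C)(C)[Si](c1ccccc1)(c1ccccc1)OCC/C=C(\C)CC/C=C(\C)CC/C=C(\Br)C(=O)OCC | intermediate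
9 | (2Z,6E,10E)-2-bromo-13-[(tert-butyldiphenylsilyl)oxy]-6,10-dimethyltrideca-2,6,10-trien-1-ol | CC(C)(C)[Si](c1ccccc1)(c1ccccc1)OCC/C=C(\C)CC/C=C(\C)CC/C=C(\Br)CO | intermediate
10 | {[(3E,7E,11Z)-12,13-dibromo-4,8-dimethyltrideca-3,7,11-trien-1-yl]oxy}(tert-butyl)diphenylsilane | CC(C)(C)[Si](c1ccccc1)(c1ccccc1)OCC/C=C(\C)CC/C=C(\C)CC/C=C(\Br)CBr | intermediate
11 | 3-methylbut-2-en-1-ol | CC(C)=CCO | starting material
12 | 3-methylbut-2-en-1-yl N,N-diisopropylcarbamate | CC(C)=CCOC(=O)N(C(C)C)C(C)C | intermediate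
13 | (R)-1-lithio-3-methylbut-2-en-1-yl N,N-diisopropylcarbamate, as its (+)-sparteine complex (not isolated) | [Li][C@@H](OC(=O)N(C(C)C)C(C)C)C=C(C)C | intermediate
14 | (4S,6Z,10E,14E)-6-bromo-17-[(tert-butyldiphenylsilyl)oxy]-2,10,14-trimethylheptadeca-2,6,10,14-tetraen-4-yl N,N-diisopropylcarbamate (not isolated) | CC(C)(C)[Si](c1ccccc1)(c1ccccc1)OCC/C=C(\C)CC/C=C(\C)CC/C=C(\Br)C[C@H](OC(=O)N(C(C)C)C(C)C)C=C(C)C | intermediate
15 | 6-lithio analogue of 14 (alkenyllithium, not isolated) | CC(C)(C)[Si](c1ccccc1)(c1ccccc1)OCC/C=C(\C)CC/C=C(\C)CC/C=C(\[Li])C[C@H](OC(=O)N(C(C)C)C(C)C)C=C(C)C | intermediate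
16 | (2Z,6E,10E)-13-[(tert-butyldiphenylsilyl)oxy]-2-[(2S)-2-hydroxy-4-methylpent-3-en-1-yl]-6,10-dimethyl-N,N-diisopropyltrideca-2,6,10-trienamide | CC(C)(C)[Si](c1ccccc1)(c1ccccc1)OCC/C=C(\C)CC/C=C(\C)CC/C=C(/C[C@H](O)C=C(C)C)C(=O)N(C(C)C)C(C)C | intermediate
17 | (3Z,5S)-3-[(4E,8E)-11-[(tert-butyldiphenylsilyl)oxy]-4,8-dimethylundeca-4,8-dien-1-ylidene]-5-(2-methylprop-1-en-1-yl)oxolan-2-one | CC(C)(C)[Si](c1ccccc1)(c1ccccc1)OCC/C=C(\C)CC/C=C(\C)CC/C=C1/C[C@@H](C=C(C)C)OC1=O | intermediate
18 | (3Z,5S)-3-[(4E,8E)-11-hydroxy-4,8-dimethylundeca-4,8-dien-1-ylidene]-5-(2-methylprop-1-en-1-yl)oxolan-2-one | OCC/C=C(\C)CC/C=C(\C)CC/C=C1/C[C@@H](C=C(C)C)OC1=O | intermediate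
19 | (3E,7E)-4,8-dimethyl-11-[(3Z,5S)-5-(2-methylprop-1-en-1-yl)-2-oxooxolan-3-ylidene]undeca-3,7-dienal | O=CC/C=C(\C)CC/C=C(\C)CC/C=C1/C[C@@H](C=C(C)C)OC1=O | intermediate
20 | 4-bromofuran-2(5H)-one | BrC1=CC(=O)OC1 | starting material
21 | (3Z,5S)-3-[(4E,8E)-11-hydroxy-4,8-dimethyl-11-(5-oxo-2,5-dihydrofuran-3-yl)undeca-4,8-dien-1-ylidene]-5-(2-methylprop-1-en-1-yl)oxolan-2-one, both C-11 epimers | OC(C/C=C(\C)CC/C=C(\C)CC/C=C1/C[C@@H](C=C(C)C)OC1=O)C1=CC(=O)OC1 | intermediate
22 | (3Z,5S)-3-[(4E,8E)-4,8-dimethyl-11-oxo-11-(5-oxo-2,5-dihydrofuran-3-yl)undeca-4,8-dien-1-ylidene]-5-(2-methylprop-1-en-1-yl)oxolan-2-one | O=C(C/C=C(\C)CC/C=C(\C)CC/C=C1/C[C@@H](C=C(C)C)OC1=O)C1=CC(=O)OC1 | intermediate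
23 | (3Z,5S)-3-[(4E,8E,11R)-11-hydroxy-4,8-dimethyl-11-(5-oxo-2,5-dihydrofuran-3-yl)undeca-4,8-dien-1-ylidene]-5-(2-methylprop-1-en-1-yl)oxolan-2-one | O[C@H](C/C=C(\C)CC/C=C(\C)CC/C=C1/C[C@@H](C=C(C)C)OC1=O)C1=CC(=O)OC1 | intermediate
24 | (1R,3E,7E)-4,8-dimethyl-11-[(3Z,5S)-5-(2-methylprop-1-en-1-yl)-2-oxooxolan-3-ylidene]-1-(5-oxo-2,5-dihydrofuran-3-yl)undeca-3,7-dien-1-yl acetate | CC(=O)O[C@H](C/C=C(\C)CC/C=C(\C)CC/C=C1/C[C@@H](C=C(C)C)OC1=O)C1=CC(=O)OC1 | target

**Step count and risks**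

Total steps: 16. Longest linear sequence: 15 (steps 1–7 and 9–16; step 8 is a one-step side branch).

Steps most likely to fail:

1. Step 9. The enantioselection may be poor if the sparteine-bound allyllithium equilibrates or reacts without facial preference. The alkenyllithium may also be quenched by proton transfer before it reaches the carbamate. Fallback from 10 to 17: the lithio derivative of 2-(2-methylprop-1-en-1-yl)-1,3-dithiane F1 (from 3-methylbut-2-enal and propane-1,3-dithiol, BF3·OEt2) is alkylated with 10 (n-BuLi, THF, −30 °C) to give the alkylated dithiane F2. Unmasking with MeI/CaCO3 in aqueous MeCN gives the enone F3. Reduction with (R)-Me-CBS and catecholborane gives the (S)-allylic alcohol F4. Palladium-catalysed carbonylative lactonisation of the vinylic bromide (Pd(PPh3)4, CO 1 atm, Et3N, MeCN, 60 °C) then rejoins the route at 17.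

2. Step 10. O-Methylation may compete at the free hydroxyl, or the hindered diisopropyl imidate may not cyclise. Fallback from 16 to 17: reduction of the amide with Cp2Zr(H)Cl (THF, rt) gives the hydroxy aldehyde, which closes to the lactol F5. Oxidation of this allylic lactol with MnO2 in CH2Cl2 gives 17.

3. Step 13. The β,γ-unsaturated aldehyde may isomerise into conjugation or enolise under the Lewis-acidic chromium conditions before it couples. Fallback from 18 to 22: two-stage oxidation (Dess–Martin, then NaClO2/NaH2PO4/2-methylbut-2-ene) gives the acid F6. Oxalyl chloride with catalytic DMF gives the acid chloride F7. Stille acylation with 4-(tributylstannyl)furan-2(5H)-one F8 (from 20 and hexabutylditin, Pd(PPh3)4), using Pd2(dba)3/AsPh3 in THF, gives ketone 22 directly.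

Further compounds
F1 | step 9 | 2-(2-methylprop-1-en-1-yl)-1,3-dithiane | CC(C)=CC1SCCCS1
F2 | step 9 | 2-[(2Z,6E,10E)-2-bromo-13-[(tert-butyldiphenylsilyl)oxy]-6,10-dimethyltrideca-2,6,10-trien-1-yl]-2-(2-methylprop-1-en-1-yl)-1,3-dithiane | CC(C)(C)[Si](c1ccccc1)(c1ccccc1)OCC/C=C(\C)CC/C=C(\C)CC/C=C(\Br)CC1(C=C(C)C)SCCCS1
F3 | step 9 | (6Z,10E,14E)-6-bromo-17-[(tert-butyldiphenylsilyl)oxy]-2,10,14-trimethylheptadeca-2,6,10,14-tetraen-4-one | CC(C)(C)[Si](c1ccccc1)(c1ccccc1)OCC/C=C(\C)CC/C=C(\C)CC/C=C(\Br)CC(=O)C=C(C)C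
F4 | step 9 | (4S,6Z,10E,14E)-6-bromo-17-[(tert-butyldiphenylsilyl)oxy]-2,10,14-trimethylheptadeca-2,6,10,14-tetraen-4-ol | CC(C)(C)[Si](c1ccccc1)(c1ccccc1)OCC/C=C(\C)CC/C=C(\C)CC/C=C(\Br)C[C@H](O)C=C(C)C
F5 | step 10 | (3Z,5S)-3-[(4E,8E)-11-[(tert-butyldiphenylsilyl)oxy]-4,8-dimethylundeca-4,8-dien-1-ylidene]-5-(2-methylprop-1-en-1-yl)oxolan-2-ol | CC(C)(C)[Si](c1ccccc1)(c1ccccc1)OCC/C=C(\C)CC/C=C(\C)CC/C=C1/C[C@@H](C=C(C)C)OC1O
F6 | step 13 | (3E,7E)-4,8-dimethyl-11-[(3Z,5S)-5-(2-methylprop-1-en-1-yl)-2-oxooxolan-3-ylidene]undeca-3,7-dienoic acid | OC(=O)C/C=C(\C)CC/C=C(\C)CC/C=C1/C[C@@H](C=C(C)C)OC1=O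
F7 | step 13 | (3E,7E)-4,8-dimethyl-11-[(3Z,5S)-5-(2-methylprop-1-en-1-yl)-2-oxooxolan-3-ylidene]undeca-3,7-dienoyl chloride | ClC(=O)C/C=C(\C)CC/C=C(\C)CC/C=C1/C[C@@H](C=C(C)C)OC1=O
F8 | step 13 | 4-(tributylstannyl)furan-2(5H)-one | CCCC[Sn](CCCC)(CCCC)C1=CC(=O)OC1
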